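**Plan**
- Retrosynthesis: the p-hydroxybenzoate is cut last (C8–O acyl bond). The C6–OH / C7–H / C8–O array is read as a C6=C7 alkene with an allylic oxygen on C8.
- What remains is a bicyclo[5.3.0]deca-1(10),6-diene. The tetrasubstituted C1=C10 alkene and the C6=C7 alkene lie 1,4 to each other in the seven-membered ring across sp3 C5, and C1/C5 are bridged by C2–C3–C4. This cyclopentane-fused cyclohepta-1,4-diene is the retron of an alkyne + vinylcyclopropane (5+2) cycloaddition, which cuts C9–C10 and C1–C5 together.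
- The acyclic precursor is cut at C5=C6 (olefination) and C4–CH3 (asymmetric methyl addition), giving a siloxycyclopropane aldehyde (C6–C9, C11–C13) and a but-2-ynyl keto phosphonate (C1–C5, C10, C14).
- Forward: cyclopropane first, chain joined, then cyclopentane and cycloheptadiene formed in one step, then the C6–C8 oxygen pattern and the ester.
- Stereochemistry: cyclopropane C7/C8 by reagent-controlled asymmetric Simmons–Smith; C4 by catalyst control; C5 by transfer from cyclopropane C7 in the cycloaddition; C6 by 8-OH-directed epoxidation; C7 by a stereospecific 1,2-hydride shift; C8 finally by 6-OH-directed anti reduction.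

Key step: step 9

Remark: locants follow guaiane numbering, used only as a skeletal name (five-membered ring C1–C5, seven-membered ring C1, C5–C10; C4 carries CH3/OH, C7 isopropyl, C10 CH3); the target is read as (4S,5S,6R,7S,8S) with H-5 defined as α. TBS = tert-butyl(dimethyl)silyl.

Step 1
Reactants: 1 ethyl 3-methylbutanoate; 2 ethyl formate
Product: 3 ethyl 2-formyl-3-methylbutanoate
Conditions: LiN(iPr)2, THF, −78 °C; then 2, −78 → 0 °C; aq. HCl
Reagents that add atoms: none
Why: Crossed Claisen condensation (C-formylation) of the ester lithium enolate with non-enolisable ethyl formate should give the β-formyl ester, drawn out of the equilibrium as its stabilised enolate; the α-centre is lost again in the next step.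

Step 2
Reactants: 3 ethyl 2-formyl-3-methylbutanoate
Product: 4 ethyl (2E)-2-({[tert-butyl(dimethyl)silyl]oxy}methylidene)-3-methylbutanoate
Conditions: TBSCl, Et3N, DMAP (cat.), CH2Cl2, 0 °C → rt
Reagents that add atoms: tert-butyldimethylsilyl chloride, CC(C)(C)[Si](C)(C)Cl
Why: O-silylation of the formyl-ester enol under non-chelating amine conditions should give the (E)-β-silyloxy acrylate (silyloxy anti to the ester, as in amine-mediated E-selective enol sulfonylation of α-formyl esters), which fixes the later trans relationship of O8 and C6 on the cyclopropane.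

Step 3
Reactants: 4 ethyl (2E)-2-({[tert-butyl(dimethyl)silyl]oxy}methylidene)-3-methylbutanoate
Product: 5 (2E)-2-({[tert-butyl(dimethyl)silyl]oxy}methylidene)-3-methylbutan-1-ol
Conditions: iBu2AlH (2.2 equiv), CH2Cl2, −78 °C; Rochelle salt
Reagents that add atoms: none
Why: 1,2-Reduction of the vinylogous carbonate ester by the aluminium hydride should give the allylic alcohol with the silyl enol ether and the alkene geometry intact.

Step 4
Reactants: 5 (2E)-2-({[tert-butyl(dimethyl)silyl]oxy}methylidene)-3-methylbutan-1-ol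
Product: 6 [(1R,2R)-2-{[tert-butyl(dimethyl)silyl]oxy}-1-(propan-2-yl)cyclopropyl]methanol
Conditions: Et2Zn, CH2I2, DME, (4S,5S)-2-butyl-N,N,N',N'-tetramethyl-1,3,2-dioxaborolane-4,5-dicarboxamide (1.2 equiv), CH2Cl2, −10 °C → rt
Reagents that add atoms: diiodomethane, ICI
Why: Dioxaborolane-mediated asymmetric Simmons–Smith cyclopropanation of an allylic alcohol, in which the zinc alkoxide bound to the chiral boronate delivers methylene cis-stereospecifically (O8 stays trans to C6) to one enantiotopic face, so C7 and C8 are set by reagent control in the facial sense established for this ligand class.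

Step 5
Reactants: 6 [(1R,2R)-2-{[tert-butyl(dimethyl)silyl]oxy}-1-(propan-2-yl)cyclopropyl]methanol
Product: 7 (1S,2R)-2-{[tert-butyl(dimethyl)silyl]oxy}-1-(propan-2-yl)cyclopropane-1-carbaldehyde
Conditions: (nPr4N)RuO4 (5 mol %), N-methylmorpholine N-oxide, 4 Å molecular sieves, CH2Cl2, 0 °C; used directly
Reagents that add atoms: none
Why: Ley–Griffith oxidation under neutral, non-nucleophilic conditions should give the non-enolisable aldehyde without opening the donor–acceptor cyclopropane.

Step 6
Reactants: 8 dimethyl (2-oxopropyl)phosphonate; 9 1-bromobut-2-yne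
Product: 10 dimethyl (2-oxohept-5-yn-1-yl)phosphonate
Conditions: NaH, THF, 0 °C; n-BuLi, 0 °C; then 9, 0 °C → rt; aq. HCl
Reagents that add atoms: none
Why: γ-Alkylation of the β-keto phosphonate dianion, whose more basic terminal carbanion attacks the propargylic bromide by SN2, forms the C2–C3 bond.

Step 7
Reactants: 7 (1S,2R)-2-{[tert-butyl(dimethyl)silyl]oxy}-1-(propan-2-yl)cyclopropane-1-carbaldehyde; 10 dimethyl (2-oxohept-5-yn-1-yl)phosphonate
Product: 11 (1E)-1-[(1R,2R)-2-{[tert-butyl(dimethyl)silyl]oxy}-1-(propan-2-yl)cyclopropyl]oct-1-en-6-yn-3-one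
Conditions: LiCl, iPr2NEt, MeCN, rt
Reagents that add atoms: none
Why: Horner–Wadsworth–Emmons olefination under mild LiCl/amine conditions should give the (E)-enone through the favoured anti oxaphosphetane, without exposing the siloxycyclopropane aldehyde to hydroxide or fluoride.

Step 8
Reactants: 11 (1E)-1-[(1R,2R)-2-{[tert-butyl(dimethyl)silyl]oxy}-1-(propan-2-yl)cyclopropyl]oct-1-en-6-yn-3-one
Product: 12 (1E,3S)-1-[(1R,2R)-2-{[tert-butyl(dimethyl)silyl]oxy}-1-(propan-2-yl)cyclopropyl]-3-methyloct-1-en-6-yn-3-ol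
Conditions: Me2Zn (3 equiv), Ti(OiPr)4 (1.2 equiv), trans-1,2-bis(2-exo-hydroxy-10-camphorsulfonamido)cyclohexane (10 mol %, the enantiomer that delivers methyl to the Re face), toluene/hexane, rt; aq. NH4Cl
Reagents that add atoms: dimethylzinc, C[Zn]C
Why: Titanium/bis(sulfonamide) diol-catalysed enantioselective 1,2-addition of a dialkylzinc to an α,β-unsaturated ketone should create the C4 tertiary carbinol by catalyst control (planar alkenyl group distinguished from the CH2CH2 chain), the remote cyclopropane centres having no influence.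

Step 9
Reactants: 12 (1E,3S)-1-[(1R,2R)-2-{[tert-butyl(dimethyl)silyl]oxy}-1-(propan-2-yl)cyclopropyl]-3-methyloct-1-en-6-yn-3-ol
Product: 13 (4S,5R,8R)-8-{[tert-butyl(dimethyl)silyl]oxy}guaia-1(10),6-dien-4-ol
Conditions: [Rh(CO)2Cl]2 (5 mol %), toluene (0.02 M), 80 °C
Reagents that add atoms: none
Why: Monovalent rhodium binds the C5=C6 alkene and cleaves the cyclopropane bond C7–C9 by oxidative addition to a trivalent rhodium σ,π-allyl; the tethered alkyne then inserts at allyl terminus C5 (C1–C5 bond) to give an eight-membered rhodacycle, and C(sp3)–C(sp2) reductive elimination forms C9–C10. The closest known reaction type is the rhodium-catalysed intramolecular (5+2) cycloaddition of alkyne-tethered vinylcyclopropanes, including 2-substituted cyclopropanes. The cyclopentane closes in a 5-exo-dig sense by alkyne insertion (C10 stays outside that ring), and the cycloheptadiene closes by reductive elimination at C9–C10 with contraction of the rhodacycle. C5 is the only new stereocentre and is dictated by cyclopropane carbon C7: in the s-cis reactive conformer C9 lies on one face of the alkene, rhodium must sit on that face to reach it, and C1 is delivered to C5 from the same face, so the (1R) cyclopropane carbon should translate into (5R), while C8 is carried through with retention and the small free 4-hydroxyl ends cis to C6. The step needs cleavage of C7–C9 and not C7–C8, which the substrate secures because insertion into C7–C8 would place rhodium on a secondary carbon bearing the bulky silyloxy group. The neutral chloride-bridged catalyst is chosen so that the tertiary allylic alcohol and the silyloxy cyclopropane are not ionised.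

Step 10
Reactants: 13 (4S,5R,8R)-8-{[tert-butyl(dimethyl)silyl]oxy}guaia-1(10),6-dien-4-ol
Product: 14 (4S,5R,8R)-guaia-1(10),6-diene-4,8-diol
Conditions: Bu4NF, THF, 0 °C → rt
Reagents that add atoms: none
Why: Fluoride-mediated cleavage of the secondary allylic silyl ether frees the 8β-hydroxyl needed as directing group; no stereocentre is touched.

Step 11
Reactants: 14 (4S,5R,8R)-guaia-1(10),6-diene-4,8-diol
Product: 15 (4S,5S,6S,7R,8R)-6,7-epoxyguai-1(10)-ene-4,8-diol
Conditions: VO(acac)2 (3 mol %), tBuOOH (1.3 equiv), CH2Cl2, 0 °C → rt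
Reagents that add atoms: tert-butyl hydroperoxide, CC(C)(C)OO
Why: Vanadium-catalysed hydroxyl-directed epoxidation, in which the allylic 8β-OH binds the metal peroxide and delivers oxygen to the syn (β) face of C6=C7 (the cis selectivity typical of cyclohept-2-enols), should set C6–O and leave the undirected tetrasubstituted C1=C10 alkene untouched.

Step 12
Reactants: 15 (4S,5S,6S,7R,8R)-6,7-epoxyguai-1(10)-ene-4,8-diol
Product: 18 (4S,5S,6S,7S)-4,6-dihydroxyguai-1(10)-en-8-one, via disilylated epoxide 16 (not isolated), via disilylated ketone 17 (not isolated)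
Conditions: Me3SiOTf (3.5 equiv), iPr2NEt, CH2Cl2, −78 → −40 °C; then 1 M citric acid, THF/H2O, 0 °C
Reagents that add atoms: none
Why: Non-aldol aldol (semipinacol) rearrangement of a 2,3-epoxy alcohol, in which the silyl triflate silylates both hydroxyls and activates the epoxide at tertiary C7 while the α-face hydride on C8, antiperiplanar to the breaking C7–O bond, shifts to C7 with inversion (7α-H, 7β-isopropyl), C8 becoming the ketone and C6 keeping its β-oxygen; mild acid then removes the trimethylsilyl groups.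

Step 13
Reactants: 18 (4S,5S,6S,7S)-4,6-dihydroxyguai-1(10)-en-8-one
Product: 19 (4S,5S,6R,7R,8S)-guai-1(10)-ene-4,6,8-triol
Conditions: Me4NBH(OAc)3, MeCN/AcOH (1:1), −30 °C
Reagents that add atoms: none
Why: Evans–Saksena reduction, in which the 6β-hydroxyl exchanges onto boron and hydride is delivered intramolecularly to the β face of the C8 ketone through a six-membered chair, should give the 1,3-anti diol (8α-OH).

Step 14
Reactants: 19 (4S,5S,6R,7R,8S)-guai-1(10)-ene-4,6,8-triol; 20 4-acetoxybenzoyl chloride
Product: 21 (4S,5S,6R,7S,8S)-4,6-dihydroxyguai-1(10)-en-8-yl 4-acetoxybenzoate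
Conditions: 20 (1.05 equiv), pyridine, CH2Cl2, −20 → 0 °C
Reagents that add atoms: none
Why: Acylation by an acid chloride under pyridine should be selective for the 8α-hydroxyl (next to the C9 methylene, trans to isopropyl) over the 6β-hydroxyl (cis to isopropyl, next to the ring fusion) and the unreactive tertiary 4-hydroxyl; DMAP is left out so that the aryl acetate is not transferred.

Step 15
Reactants: 21 (4S,5S,6R,7S,8S)-4,6-dihydroxyguai-1(10)-en-8-yl 4-acetoxybenzoate
Product: 22 (4S,5S,6R,7S,8S)-4,6-dihydroxyguai-1(10)-en-8-yl 4-hydroxybenzoate (target)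
Conditions: NH4OAc, MeOH/H2O (4:1), rt
Reagents that add atoms: none
Why: Chemoselective solvolysis of the aryl acetate, far more electrophilic than the secondary alkyl benzoate, should free the phenol without cleaving the C8 ester.

**Compound list**
1 | ethyl 3-methylbutanoate | CCOC(=O)CC(C)C | starting material
2 | ethyl formate | CCOC=O | starting material
3 | ethyl 2-formyl-3-methylbutanoate (racemic, aldehyde/enol mixture) | CCOC(=O)C(C=O)C(C)C | intermediate
4 | ethyl (2E)-2-({[tert-butyl(dimethyl)silyl]oxy}methylidene)-3-methylbutanoate | CCOC(=O)/C(C(C)C)=C/O[Si](C)(C)C(C)(C)C | intermediate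
5 | (2E)-2-({[tert-butyl(dimethyl)silyl]oxy}methylidene)-3-methylbutan-1-ol | OC/C(C(C)C)=C/O[Si](C)(C)C(C)(C)C | intermediate
6 | [(1R,2R)-2-{[tert-butyl(dimethyl)silyl]oxy}-1-(propan-2-yl)cyclopropyl]methanol | OC[C@]1(C(C)C)C[C@H]1O[Si](C)(C)C(C)(C)C | intermediate
7 | (1S,2R)-2-{[tert-butyl(dimethyl)silyl]oxy}-1-(propan-2-yl)cyclopropane-1-carbaldehyde | O=C[C@]1(C(C)C)C[C@H]1O[Si](C)(C)C(C)(C)C | intermediate
8 | dimethyl (2-oxopropyl)phosphonate | CC(=O)CP(=O)(OC)OC | starting material
9 | 1-bromobut-2-yne | CC#CCBr | starting material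
10 | dimethyl (2-oxohept-5-yn-1-yl)phosphonate | CC#CCCC(=O)CP(=O)(OC)OC | intermediate
11 | (1E)-1-[(1R,2R)-2-(TBS-oxy)-1-(propan-2-yl)cyclopropyl]oct-1-en-6-yn-3-one | CC#CCCC(=O)/C=C/[C@]1(C(C)C)C[C@H]1O[Si](C)(C)C(C)(C)C | intermediate
12 | (1E,3S)-1-[(1R,2R)-2-(TBS-oxy)-1-(propan-2-yl)cyclopropyl]-3-methyloct-1-en-6-yn-3-ol | CC#CCC[C@](C)(O)/C=C/[C@]1(C(C)C)C[C@H]1O[Si](C)(C)C(C)(C)C | intermediate
13 | (4S,5R,8R)-8-(TBS-oxy)guaia-1(10),6-dien-4-ol (8β-silyloxy, 5α-H) | CC1=C2CC[C@](C)(O)[C@@H]2C=C(C(C)C)[C@H](O[Si](C)(C)C(C)(C)C)C1 | intermediate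
14 | (4S,5R,8R)-guaia-1(10),6-diene-4,8-diol | CC1=C2CC[C@](C)(O)[C@@H]2C=C(C(C)C)[C@H](O)C1 | intermediate
15 | (4S,5S,6S,7R,8R)-6,7-epoxyguai-1(10)-ene-4,8-diol (6β,7β-epoxide) | CC1=C2CC[C@](C)(O)[C@@H]2[C@@H]3O[C@]3(C(C)C)[C@H](O)C1 | intermediate
16 | 4,8-bis(trimethylsilyl) ether of 15 | CC1=C2CC[C@](C)(O[Si](C)(C)C)[C@@H]2[C@@H]3O[C@]3(C(C)C)[C@H](O[Si](C)(C)C)C1 | intermediate
17 | 4,6-bis(trimethylsilyl) ether of 18 | CC1=C2CC[C@](C)(O[Si](C)(C)C)[C@@H]2[C@H](O[Si](C)(C)C)[C@H](C(C)C)C(=O)C1 | intermediate
18 | (4S,5S,6S,7S)-4,6-dihydroxyguai-1(10)-en-8-one | CC1=C2CC[C@](C)(O)[C@@H]2[C@H](O)[C@H](C(C)C)C(=O)C1 | intermediate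
19 | (4S,5S,6R,7R,8S)-guai-1(10)-ene-4,6,8-triol | CC1=C2CC[C@](C)(O)[C@@H]2[C@H](O)[C@H](C(C)C)[C@@H](O)C1 | intermediate
20 | 4-acetoxybenzoyl chloride | CC(=O)Oc1ccc(cc1)C(Cl)=O | starting material
21 | (4S,5S,6R,7S,8S)-4,6-dihydroxyguai-1(10)-en-8-yl 4-acetoxybenzoate | CC1=C2CC[C@](C)(O)[C@@H]2[C@H](O)[C@H](C(C)C)[C@@H](OC(=O)c2ccc(OC(C)=O)cc2)C1 | intermediate
22 | (4S,5S,6R,7S,8S)-4,6-dihydroxyguai-1(10)-en-8-yl 4-hydroxybenzoate | CC1=C2CC[C@](C)(O)[C@@H]2[C@H](O)[C@H](C(C)C)[C@@H](OC(=O)c2ccc(O)cc2)C1 | target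

**Count**
Total steps: 15. Longest linear sequence: 14 (steps 1–5 and 7–15); step 6 is a one-step side branch.

**Steps most likely to fail**

Step 9. The metal may insert into the oxygen-bearing C7–C8 bond instead of C7–C9, which would give the regioisomeric adduct with the opposite C5 configuration, or the donor-substituted vinylcyclopropane may isomerise to a cyclopentene. The fallback places the silyloxy group cis to the vinyl group, where cleavage of its own bond is blocked because the substituent would point at the metal, and inverts C8 afterwards. It sets out from 3: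
- Silylation through the lithium chelate (LiN(SiMe3)2, TBSCl, THF, −78 °C) gives the (Z)-silyl enol ether F1, and iBu2AlH reduction gives the (Z)-allylic alcohol F2.
- The same asymmetric cyclopropanation gives the cis cyclopropylmethanol F3, and oxidation gives the aldehyde F4.
- Olefination with 10 gives the enone F5, and the same methyl addition gives the carbinol F6.
- The rhodium-catalysed cycloaddition should then give the 8α-silyloxy diene F7, and Bu4NF gives the 8α-alcohol F8.
- Mitsunobu reaction (PPh3, diisopropyl azodicarboxylate, 4-nitrobenzoic acid) gives the inverted 8β-ester F9, and K2CO3/MeOH returns to the route at 14.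

Step 12. The cation-like C7 may be intercepted by migration of C9 (ring contraction), by transannular attack of the C1=C10 alkene or by elimination, and the product ketone may be converted to a silyl dienol ether and reprotonated into conjugation. The fallback avoids the cationic manifold. It sets out from 15: Dess–Martin oxidation of the 8-hydroxyl gives the epoxy ketone F10, and SmI2 (THF/MeOH, −78 °C) cleaves the C7–O bond α to the ketone. Protonation of the samarium enolate on the α face, anti to the C6 oxygen, should then give 18, where the fallback rejoins the route.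

Step 8. Facial discrimination between the alkenyl group and the CH2CH2 chain may be poor, and methyl transfer from Me2Zn may be slow. The fallback reverses the roles so that the catalyst distinguishes methyl from alkenyl, its best-differentiated ketone class. It sets out from 7 and 8: the same LiCl/amine olefination gives the methyl enone F11. Pent-3-yn-1-ol is converted (I2, PPh3, imidazole) to the iodide F12 and then (Et2Zn, CuI cat.) to the dialkylzinc F13. F13 is added to F11 with Ti(OiPr)4 and the antipodal bis(sulfonamide) diol ligand (Si-face delivery), which returns to the route at 12.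

**Further compounds**
F1 | step 9 | ethyl (2Z)-2-({[tert-butyl(dimethyl)silyl]oxy}methylidene)-3-methylbutanoate | CCOC(=O)/C(C(C)C)=C\O[Si](C)(C)C(C)(C)C
F2 | step 9 | (2Z)-2-({[tert-butyl(dimethyl)silyl]oxy}methylidene)-3-methylbutan-1-ol | OC/C(C(C)C)=C\O[Si](C)(C)C(C)(C)C
F3 | step 9 | [(1R,2S)-2-(TBS-oxy)-1-(propan-2-yl)cyclopropyl]methanol | OC[C@]1(C(C)C)C[C@@H]1O[Si](C)(C)C(C)(C)C
F4 | step 9 | (1S,2S)-2-(TBS-oxy)-1-(propan-2-yl)cyclopropane-1-carbaldehyde | O=C[C@]1(C(C)C)C[C@@H]1O[Si](C)(C)C(C)(C)C
F5 | step 9 | (1E)-1-[(1R,2S)-2-(TBS-oxy)-1-(propan-2-yl)cyclopropyl]oct-1-en-6-yn-3-one | CC#CCCC(=O)/C=C/[C@]1(C(C)C)C[C@@H]1O[Si](C)(C)C(C)(C)C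
F6 | step 9 | (1E,3S)-1-[(1R,2S)-2-(TBS-oxy)-1-(propan-2-yl)cyclopropyl]-3-methyloct-1-en-6-yn-3-ol | CC#CCC[C@](C)(O)/C=C/[C@]1(C(C)C)C[C@@H]1O[Si](C)(C)C(C)(C)C
F7 | step 9 | (4S,5R,8S)-8-(TBS-oxy)guaia-1(10),6-dien-4-ol | CC1=C2CC[C@](C)(O)[C@@H]2C=C(C(C)C)[C@@H](O[Si](C)(C)C(C)(C)C)C1
F8 | step 9 | (4S,5R,8S)-guaia-1(10),6-diene-4,8-diol | CC1=C2CC[C@](C)(O)[C@@H]2C=C(C(C)C)[C@@H](O)C1
F9 | step 9 | (4S,5R,8R)-4-hydroxyguaia-1(10),6-dien-8-yl 4-nitrobenzoate | CC1=C2CC[C@](C)(O)[C@@H]2C=C(C(C)C)[C@H](OC(=O)c2ccc(cc2)[N+](=O)[O-])C1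
F10 | step 12 | (4S,5S,6S,7S)-6,7-epoxy-4-hydroxyguai-1(10)-en-8-one | CC1=C2CC[C@](C)(O)[C@@H]2[C@@H]3O[C@]3(C(C)C)C(=O)C1
F11 | step 8 | (3E)-4-[(1R,2R)-2-(TBS-oxy)-1-(propan-2-yl)cyclopropyl]but-3-en-2-one | CC(=O)/C=C/[C@]1(C(C)C)C[C@H]1O[Si](C)(C)C(C)(C)C
F12 | step 8 | 5-iodopent-2-yne | CC#CCCI
F13 | step 8 | bis(pent-3-yn-1-yl)zinc | CC#CCC[Zn]CCC#CC
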